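**Strategy.** Ring A is closed by a formal [5+1] annulation in which one carbon, C4, is stitched between C9 and C5. Its precursor is a spiro α-methylene δ-lactone (rings B, C and D complete): the exocyclic C8=C9, activated by the lactone carbonyl C10, is a Michael acceptor, and the two-carbon chain on C7 ends in a C5 mesylate. Sodium diethyl oxalacetate adds through its central carbon to C9, the lactone enolate is protonated at C8 anti to the C7 chain (cis A/B fusion), and the still acidic C4–H then displaces the mesylate, forming C4–C5. The two carbonyl groups on C4 become the propanoic acid side chain; rings B–D grow from desymmetrised 4,4-dimethylcyclohexadienone.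

Key step: step 9

Remark (labels): atoms are counted along the target SMILES (C1 methyl, C2, C3 carboxyl, C4–C9 ring A, C10 lactone carbonyl, O11, C12, spiro C13, C14 ketone, C15, C16, O17, C18, C19, C20 CMe2). Ring A = cyclohexane, ring B = δ-lactone, ring C = cyclohexanone, ring D = tetrahydrofuran.

Step 1
Reactants: 1 4,4-dimethylcyclohex-2-en-1-one
Product: 2 4,4-dimethylcyclohexa-2,5-dien-1-one
Conditions: DDQ (1.3 equiv), 1,4-dioxane, reflux
Reagents that add atoms: none
Why: Quinone dehydrogenation of the enone (hydride abstraction from its dienol) should give the cross-conjugated dienone; no stereocentre is involved.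

Step 2
Reactants: 2 4,4-dimethylcyclohexa-2,5-dien-1-one; 3 [(dimethylphenylsilyl)methyl]magnesium chloride
Product: 4 (5R)-5-{[dimethyl(phenyl)silyl]methyl}-4,4-dimethylcyclohex-2-en-1-one
Conditions: 3 (1.1 equiv), CuBr·SMe2 (5 mol %), (R,S)-Josiphos (6 mol %, enantiomer chosen to give (R)-4), t-BuOMe, −78 °C; aq. NH4Cl
Reagents that add atoms: none
Why: Copper-catalysed asymmetric conjugate addition of a Grignard reagent desymmetrises the prochiral dienone, the chiral diphosphine setting C19, and the magnesium dienolate formed is inert to a second addition; the silylmethyl group is a masked hydroxymethyl group (C18–O17).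

Step 3
Reactants: 4 (5R)-5-{[dimethyl(phenyl)silyl]methyl}-4,4-dimethylcyclohex-2-en-1-one; 5 methyl (2E)-3-methoxyprop-2-enoate
Product: 7 methyl (2E)-3-[(1S,6S)-6-{[dimethyl(phenyl)silyl]methyl}-1-(hydroxymethyl)-5,5-dimethyl-2-oxocyclohex-3-en-1-yl]prop-2-enoate, via keto ester 6 (not isolated)
Conditions: LDA (1.05 equiv), THF, −78 °C; 5 (1.1 equiv), −78 → −30 °C; CH2O (g, from paraformaldehyde), −78 °C; aq. NH4Cl
Reagents that add atoms: formaldehyde (C=O)
Why: The α′-lithium dienolate undergoes addition–elimination (vinylic substitution) on the β-methoxyacrylate to give 6, the methoxide set free regenerates its extended enolate, and the α-selective aldol addition to formaldehyde should occur anti to the pseudoaxial C18 substituent on C19, setting the quaternary centre C13.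

Step 4
Reactants: 7 methyl (2E)-3-[(1S,6S)-6-{[dimethyl(phenyl)silyl]methyl}-1-(hydroxymethyl)-5,5-dimethyl-2-oxocyclohex-3-en-1-yl]prop-2-enoate
Product: 9 (6S,11S)-11-{[dimethyl(phenyl)silyl]methyl}-10,10-dimethyl-2-oxaspiro[5.5]undeca-4,8-diene-3,7-dione, via (Z)-ester 8 (not isolated)
Conditions: PhSH (0.2 equiv), AIBN (0.1 equiv), toluene, 80 °C; then CSA (5 mol %)
Reagents that add atoms: none
Why: Reversible addition of the phenylthiyl radical interconverts the E and Z enoates, and the minor Z isomer is drained irreversibly by lactonisation of the C12 hydroxyl onto C10 (transesterification), closing ring B without touching a stereocentre.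

Step 5
Reactants: 9 (6S,11S)-11-{[dimethyl(phenyl)silyl]methyl}-10,10-dimethyl-2-oxaspiro[5.5]undeca-4,8-diene-3,7-dione
Product: 11 (1S,2S,5S)-8,8-dimethylspiro[6-oxabicyclo[3.2.1]octane-2,3'-(3',6'-dihydro-2'H-pyran)]-3,6'-dione (ring B = 5,6-dihydropyran-2-one; rings C and D closed), via hydroxy enone 10 (not isolated)
Conditions: KBr, AcOOH, NaOAc, AcOH, 0 °C → rt; then DBU (0.2 equiv), CH2Cl2, rt
Reagents that add atoms: peracetic acid (CC(=O)OO)
Why: Fleming–Tamao oxidation (bromodesilylation of the phenyl group, then peracid oxidation of the C18–Si bond with retention) unmasks the C18 hydroxyl, which closes ring D by intramolecular oxa-Michael addition to C16, the bridging geometry fixing the new centre C16.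

Step 6
Reactants: 11 (1S,2S,5S)-8,8-dimethylspiro[6-oxabicyclo[3.2.1]octane-2,3'-(3',6'-dihydro-2'H-pyran)]-3,6'-dione; 12 vinylmagnesium bromide
Product: 13 (1S,2S,4'R,5S,5'S)-4'-ethenyl-5'-(hydroxymethyl)-8,8-dimethylspiro[6-oxabicyclo[3.2.1]octane-2,3'-oxane]-3,6'-dione
Conditions: 12 (2.2 equiv), CuBr·SMe2 (1.1 equiv), THF, −78 → −40 °C; CH2O (g, from paraformaldehyde), −78 °C; aq. NH4Cl
Reagents that add atoms: formaldehyde (C=O)
Why: Cuprate conjugate addition to the unsaturated lactone should place the vinyl group on C7 from the ring B face anti to the bulky bridgehead C19 (syn to C14), and the enolate is trapped by aldol addition to formaldehyde at C8 (anti to the vinyl group; this centre is erased in step 8).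

Step 7
Reactants: 13 (1S,2S,4'R,5S,5'S)-4'-ethenyl-5'-(hydroxymethyl)-8,8-dimethylspiro[6-oxabicyclo[3.2.1]octane-2,3'-oxane]-3,6'-dione
Product: 15 (1S,2S,4'R,5S,5'S)-4'-(2-hydroxyethyl)-5'-(hydroxymethyl)-8,8-dimethylspiro[6-oxabicyclo[3.2.1]octane-2,3'-oxane]-3,6'-dione, via bis-boryl species 14 (not isolated)
Conditions: catecholborane (3 equiv), RhCl(PPh3)3 (2 mol %), THF, 0 °C → rt; then H2O2, pH 7 buffer, 0 °C
Reagents that add atoms: hydrogen peroxide (OO)
Why: Rhodium-catalysed hydroboration with catecholborane is anti-Markovnikov and selective for the terminal alkene over ketone and lactone, and oxidation gives the C5 alcohol without touching a stereocentre.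

Step 8
Reactants: 15 (1S,2S,4'R,5S,5'S)-4'-(2-hydroxyethyl)-5'-(hydroxymethyl)-8,8-dimethylspiro[6-oxabicyclo[3.2.1]octane-2,3'-oxane]-3,6'-dione
Product: 17 2-[(1S,2S,4'S,5S)-8,8-dimethyl-5'-methylidene-3,6'-dioxospiro[6-oxabicyclo[3.2.1]octane-2,3'-oxan]-4'-yl]ethyl methanesulfonate, via bis-mesylate 16 (not isolated)
Conditions: MsCl (2.4 equiv), Et3N (6 equiv), CH2Cl2, 0 → 40 °C
Reagents that add atoms: methanesulfonyl chloride (CS(=O)(=O)Cl)
Why: Both primary alcohols are mesylated, and the C9 mesylate, β to the lactone carbonyl, is lost by E1cB elimination to the α-methylene lactone while the C5 mesylate persists.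

Step 9
Reactants: 17 2-[(1S,2S,4'S,5S)-8,8-dimethyl-5'-methylidene-3,6'-dioxospiro[6-oxabicyclo[3.2.1]octane-2,3'-oxan]-4'-yl]ethyl methanesulfonate; 18 sodium diethyl oxalacetate
Product: 20 ethyl (1'S,4S,4aR,5'S,8aS)-7-(2-ethoxy-2-oxoacetyl)-8',8'-dimethyl-1,3'-dioxooctahydrospiro[isochromene-4,2'-[6]oxabicyclo[3.2.1]octane]-7-carboxylate (C7 of the isochromane, = C4, as an epimer mixture), via Michael adduct 19 (not isolated)
Conditions: 18 (1.2 equiv), NaI (0.2 equiv), DMF, 0 → 50 °C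
Reagents that add atoms: none
Why: The oxalacetate enolate adds through C4 to the exocyclic C9 of the α-methylene lactone (Michael addition), proton transfer from the doubly activated C4–H to the lactone enolate gives 19 and regenerates a C4 carbanion, and this closes ring A by intramolecular SN2 displacement at C5 (6-exo-tet, iodide-assisted), so that the C4–C5 bond is the ring-closing bond. The closest known reaction type is the Michael addition–intramolecular alkylation annulation of β-keto esters and malonates with acceptors that carry a remote leaving group. C8 is set in the protonation, which should occur anti to the C7 side chain, held pseudoaxial by A(1,2) strain with the C9 substituent, as in the kinetic protonation of 2,3-disubstituted cyclic enolates, giving the cis A/B fusion (H7 and H8 syn). C4 becomes quaternary and its configuration does not matter because it is reset in step 10. Chemoselectivity rests on acidity, since only the oxalacetate C–H, not the ketone C15–H or lactone C8–H, is ionised by the sodium salt, and C-alkylation gives a six-membered ring whereas O-alkylation would need an eight-membered one. The required order, Michael addition before alkylation, is secured by the much higher electrophilicity of the α-methylene lactone compared with a primary mesylate.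

Step 10
Reactants: 20 ethyl (1'S,4S,4aR,5'S,8aS)-7-(2-ethoxy-2-oxoacetyl)-8',8'-dimethyl-1,3'-dioxooctahydrospiro[isochromene-4,2'-[6]oxabicyclo[3.2.1]octane]-7-carboxylate
Product: 22 2-[(1'S,4S,4aR,5'S,7R,8aS)-8',8'-dimethyl-1,3'-dioxooctahydrospiro[isochromene-4,2'-[6]oxabicyclo[3.2.1]octan]-7-yl]-2-oxoacetic acid, via diacid 21 (not isolated)
Conditions: 6 M HCl, AcOH, 90 °C
Reagents that add atoms: water (O)
Why: Acid hydrolysis of both ethyl esters and decarboxylation of the β-keto acid at C4 (the classical cleavage of an α-oxalyl ester to an α-keto acid) leaves C4 α to the ketone C2, where it should equilibrate to the equatorial 7R configuration, trans to C10 and to C13.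

Step 11
Reactants: 22 2-[(1'S,4S,4aR,5'S,7R,8aS)-8',8'-dimethyl-1,3'-dioxooctahydrospiro[isochromene-4,2'-[6]oxabicyclo[3.2.1]octan]-7-yl]-2-oxoacetic acid
Product: 23 2-[(1'S,4S,4aR,5'S,7R,8aS)-8',8'-dimethyl-1,3'-dioxooctahydrospiro[isochromene-4,2'-[6]oxabicyclo[3.2.1]octan]-7-yl]prop-2-enoic acid
Conditions: Ph3PCH3Br (3.2 equiv), KHMDS (3.1 equiv), THF, 0 °C; then 22, 0 °C → rt; 1 M HCl work-up
Reagents that add atoms: methyltriphenylphosphonium bromide (C[P+](c1ccccc1)(c1ccccc1)c1ccccc1.[Br-])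
Why: Wittig methylenation should take place at the α-keto carboxylate carbonyl C2, which is far more electrophilic and less hindered than the neopentyl ketone C14 flanked by the quaternary C13.

Step 12
Reactants: 23 2-[(1'S,4S,4aR,5'S,7R,8aS)-8',8'-dimethyl-1,3'-dioxooctahydrospiro[isochromene-4,2'-[6]oxabicyclo[3.2.1]octan]-7-yl]prop-2-enoic acid
Product: 24 (2R)-2-[(1'S,4S,4aR,5'S,7R,8aS)-8',8'-dimethyl-1,3'-dioxooctahydrospiro[isochromene-4,2'-[6]oxabicyclo[3.2.1]octan]-7-yl]propanoic acid (target)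
Conditions: H2 (60 bar), Ru(OAc)2[(R)-H8-BINAP] (1 mol %), MeOH, rt
Reagents that add atoms: none
Why: Carboxylate-directed asymmetric hydrogenation of a 2-substituted acrylic acid sets C2 under catalyst control, which is needed because C4 is locally symmetric (C5 and C9 are both CH2); the ligand enantiomer is the one expected to give 2R by analogy with 2-arylacrylic acids.

**Compound list**

1 | 4,4-dimethylcyclohex-2-en-1-one | CC1(C)CCC(=O)C=C1 | starting material
2 | 4,4-dimethylcyclohexa-2,5-dien-1-one | CC1(C)C=CC(=O)C=C1 | intermediate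
3 | [(dimethylphenylsilyl)methyl]magnesium chloride | C[Si](C)(C[Mg]Cl)c1ccccc1 | starting material
4 | (5R)-5-{[dimethyl(phenyl)silyl]methyl}-4,4-dimethylcyclohex-2-en-1-one | O=C1C=CC(C)(C)[C@H](C[Si](C)(C)c2ccccc2)C1 | intermediate
5 | methyl (2E)-3-methoxyprop-2-enoate | CO/C=C/C(=O)OC | starting material
6 | methyl (2E)-3-[(6R)-6-{[dimethyl(phenyl)silyl]methyl}-5,5-dimethyl-2-oxocyclohex-3-en-1-yl]prop-2-enoate (ring C1 undefined; present as its lithium dienolate) | COC(=O)/C=C/C1C(=O)C=CC(C)(C)[C@@H]1C[Si](C)(C)c1ccccc1 | intermediate (not isolated)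
7 | methyl (2E)-3-[(1S,6S)-6-{[dimethyl(phenyl)silyl]methyl}-1-(hydroxymethyl)-5,5-dimethyl-2-oxocyclohex-3-en-1-yl]prop-2-enoate | OC[C@@]1(/C=C/C(=O)OC)C(=O)C=CC(C)(C)[C@@H]1C[Si](C)(C)c1ccccc1 | intermediate
8 | methyl (2Z)-3-[(1S,6S)-6-{[dimethyl(phenyl)silyl]methyl}-1-(hydroxymethyl)-5,5-dimethyl-2-oxocyclohex-3-en-1-yl]prop-2-enoate | OC[C@@]1(/C=C\C(=O)OC)C(=O)C=CC(C)(C)[C@@H]1C[Si](C)(C)c1ccccc1 | intermediate (not isolated)
9 | (6S,11S)-11-{[dimethyl(phenyl)silyl]methyl}-10,10-dimethyl-2-oxaspiro[5.5]undeca-4,8-diene-3,7-dione | O=C1C=C[C@]2(CO1)C(=O)C=CC(C)(C)[C@@H]2C[Si](C)(C)c1ccccc1 | intermediate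
10 | (6S,11S)-11-(hydroxymethyl)-10,10-dimethyl-2-oxaspiro[5.5]undeca-4,8-diene-3,7-dione | O=C1C=C[C@]2(CO1)C(=O)C=CC(C)(C)[C@@H]2CO | intermediate (not isolated)
11 | (1S,2S,5S)-8,8-dimethylspiro[6-oxabicyclo[3.2.1]octane-2,3'-(3',6'-dihydro-2'H-pyran)]-3,6'-dione | O=C1C=C[C@]2(CO1)C(=O)C[C@@H]3OC[C@H]2C3(C)C | intermediate
12 | vinylmagnesium bromide | C=C[Mg]Br | starting material
13 | (1S,2S,4'R,5S,5'S)-4'-ethenyl-5'-(hydroxymethyl)-8,8-dimethylspiro[6-oxabicyclo[3.2.1]octane-2,3'-oxane]-3,6'-dione | C=C[C@@H]1[C@@H](CO)C(=O)OC[C@]12C(=O)C[C@@H]3OC[C@H]2C3(C)C | intermediate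
14 | bis(1,3,2-benzodioxaborol-2-yl) derivative of 15 (C5–B alkylboronate and C9–O–B borate) | B1(CC[C@@H]2[C@@H](COB3Oc4ccccc4O3)C(=O)OC[C@]25C(=O)C[C@@H]6OC[C@H]5C6(C)C)Oc2ccccc2O1 | intermediate (not isolated)
15 | (1S,2S,4'R,5S,5'S)-4'-(2-hydroxyethyl)-5'-(hydroxymethyl)-8,8-dimethylspiro[6-oxabicyclo[3.2.1]octane-2,3'-oxane]-3,6'-dione | OCC[C@@H]1[C@@H](CO)C(=O)OC[C@]12C(=O)C[C@@H]3OC[C@H]2C3(C)C | intermediate
16 | bis(methanesulfonate) of diol 15 | CS(=O)(=O)OCC[C@@H]1[C@@H](COS(C)(=O)=O)C(=O)OC[C@]12C(=O)C[C@@H]3OC[C@H]2C3(C)C | intermediate (not isolated)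
17 | 2-[(1S,2S,4'S,5S)-8,8-dimethyl-5'-methylidene-3,6'-dioxospiro[6-oxabicyclo[3.2.1]octane-2,3'-oxan]-4'-yl]ethyl methanesulfonate | CS(=O)(=O)OCC[C@@H]1C(=C)C(=O)OC[C@]12C(=O)C[C@@H]3OC[C@H]2C3(C)C | intermediate
18 | sodium diethyl oxalacetate (sodium 1,4-diethoxy-1,4-dioxobut-2-en-2-olate) | [Na+].CCOC(=O)C=C([O-])C(=O)OCC | starting material
19 | diethyl 2-{[(1S,2S,4'R,5S,5'S)-4'-[2-(methanesulfonyloxy)ethyl]-8,8-dimethyl-3,6'-dioxospiro[6-oxabicyclo[3.2.1]octane-2,3'-oxan]-5'-yl]methyl}-3-oxobutanedioate (formed as its sodium enolate; succinate C2 undefined) | CCOC(=O)C(=O)C(C(=O)OCC)C[C@H]1[C@@H](CCOS(C)(=O)=O)[C@]2(COC1=O)C(=O)C[C@@H]3OC[C@H]2C3(C)C | intermediate (not isolated)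
20 | ethyl (1'S,4S,4aR,5'S,8aS)-7-(2-ethoxy-2-oxoacetyl)-8',8'-dimethyl-1,3'-dioxooctahydrospiro[isochromene-4,2'-[6]oxabicyclo[3.2.1]octane]-7-carboxylate (C7 epimers) | CCOC(=O)C(=O)C1(C(=O)OCC)CC[C@@H]2[C@H](C1)C(=O)OC[C@]23C(=O)C[C@@H]4OC[C@H]3C4(C)C | intermediate
21 | (1'S,4S,4aR,5'S,8aS)-7-(carboxycarbonyl)-8',8'-dimethyl-1,3'-dioxooctahydrospiro[isochromene-4,2'-[6]oxabicyclo[3.2.1]octane]-7-carboxylic acid | OC(=O)C(=O)C1(C(=O)O)CC[C@@H]2[C@H](C1)C(=O)OC[C@]23C(=O)C[C@@H]4OC[C@H]3C4(C)C | intermediate (not isolated)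
22 | 2-[(1'S,4S,4aR,5'S,7R,8aS)-8',8'-dimethyl-1,3'-dioxooctahydrospiro[isochromene-4,2'-[6]oxabicyclo[3.2.1]octan]-7-yl]-2-oxoacetic acid | OC(=O)C(=O)[C@@H]1CC[C@@H]2[C@H](C1)C(=O)OC[C@]23C(=O)C[C@@H]4OC[C@H]3C4(C)C | intermediate
23 | 2-[(1'S,4S,4aR,5'S,7R,8aS)-8',8'-dimethyl-1,3'-dioxooctahydrospiro[isochromene-4,2'-[6]oxabicyclo[3.2.1]octan]-7-yl]prop-2-enoic acid | C=C(C(=O)O)[C@@H]1CC[C@@H]2[C@H](C1)C(=O)OC[C@]23C(=O)C[C@@H]4OC[C@H]3C4(C)C | intermediate
24 | (2R)-2-[(1'S,4S,4aR,5'S,7R,8aS)-8',8'-dimethyl-1,3'-dioxooctahydrospiro[isochromene-4,2'-[6]oxabicyclo[3.2.1]octan]-7-yl]propanoic acid | C[C@@H](C(=O)O)[C@@H]1CC[C@@H]2[C@H](C1)C(=O)OC[C@]21C(=O)C[C@@H]2OC[C@H]1C2(C)C | target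

**Total step count:** 12. **Longest linear sequence:** 12 steps (from 1).

**Steps most likely to fail**

Step 9 (key annulation). The ring closure by SN2 may be outrun by intermolecular alkylation or by elimination of the mesylate, and the C8 configuration rests on one kinetic protonation. The fallback changes the ring-closing reaction from alkylation to aldol addition, still forming C4–C5. It sets out from 11: allyl cuprate addition (allylmagnesium bromide, CuBr·SMe2) with formaldehyde trapping should give (1S,2S,4'R,5S,5'S)-5'-(hydroxymethyl)-8,8-dimethyl-4'-(prop-2-en-1-yl)spiro[6-oxabicyclo[3.2.1]octane-2,3'-oxane]-3,6'-dione F1. MsCl/Et3N then gives the α-methylene lactone (1S,2S,4'S,5S)-8,8-dimethyl-5'-methylidene-4'-(prop-2-en-1-yl)spiro[6-oxabicyclo[3.2.1]octane-2,3'-oxane]-3,6'-dione F2. Ozonolysis limited to the electron-rich terminal alkene (O3, CH2Cl2, −78 °C, one equivalent; PPh3) gives 2-[(1S,2S,4'S,5S)-8,8-dimethyl-5'-methylidene-3,6'-dioxospiro[6-oxabicyclo[3.2.1]octane-2,3'-oxan]-4'-yl]acetaldehyde F3. With 18 in DMF, Michael addition at C9 is followed by aldol closure of the C4 carbanion onto the C5 aldehyde to give ethyl (1'S,4S,4aR,5'S,8aS)-7-(2-ethoxy-2-oxoacetyl)-6-hydroxy-8',8'-dimethyl-1,3'-dioxooctahydrospiro[isochromene-4,2'-[6]oxabicyclo[3.2.1]octane]-7-carboxylate F4. Hot 6 M HCl/AcOH hydrolyses, decarboxylates and dehydrates it to the C4=C5 enone acid 2-[(1'S,4S,4aR,5'S,8aS)-8',8'-dimethyl-1,3'-dioxo-3,4a,5,8,8a-pentahydrospiro[isochromene-4,2'-[6]oxabicyclo[3.2.1]octan]-7-yl]-2-oxoacetic acid F5. Hydrogenation (H2, Pd/C, EtOAc) saturates C4=C5, C4 equilibrates next to the ketone, and the route is rejoined at 22.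

Step 3 (one-pot vinylation and hydroxymethylation). Formaldehyde may attack C8 instead of C13 of the extended enolate, the enolate oxygen may acylate to a fused 2-pyranone, or the aldol may revert. The fallback builds the lactone from an allyl group, so no extended enolate is involved. It sets out from 4: LDA/allyl bromide should give (5R)-5-{[dimethyl(phenyl)silyl]methyl}-4,4-dimethyl-6-(prop-2-en-1-yl)cyclohex-2-en-1-one F6. LDA then CH2O (anti to C18) gives (5S,6S)-5-{[dimethyl(phenyl)silyl]methyl}-6-(hydroxymethyl)-4,4-dimethyl-6-(prop-2-en-1-yl)cyclohex-2-en-1-one F7. RhCl(PPh3)3/catecholborane then H2O2 gives (5S,6S)-5-{[dimethyl(phenyl)silyl]methyl}-6-(hydroxymethyl)-6-(3-hydroxypropyl)-4,4-dimethylcyclohex-2-en-1-one F8. TEMPO/PhI(OAc)2 oxidises the less hindered carbinol first and lactonises to (6S,11S)-11-{[dimethyl(phenyl)silyl]methyl}-10,10-dimethyl-2-oxaspiro[5.5]undec-8-ene-3,7-dione F9. Palladium-catalysed α,β-dehydrogenation of the lactone zinc enolate (LiTMP, ZnCl2, [Pd(allyl)Cl]2, diethyl allyl phosphate) rejoins the route at 9, so step 4 is bypassed as well.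

Step 2 (asymmetric conjugate addition). The silylmethyl group may transfer sluggishly from copper, and enantiofacial discrimination at the β-carbon next to the quaternary C20 may be poor. The fallback replaces asymmetric catalysis by resolution. It sets out from 2: achiral copper catalysis (3, CuI·2LiCl, TMSCl, THF, −40 °C) should give racemic 5-{[dimethyl(phenyl)silyl]methyl}-4,4-dimethylcyclohex-2-en-1-one F10, which is separated by preparative chromatography on a chiral stationary phase (amylose carbamate); the (R)-enantiomer is compound 4.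

Further compounds
F1 | step 9 | (1S,2S,4'R,5S,5'S)-5'-(hydroxymethyl)-8,8-dimethyl-4'-(prop-2-en-1-yl)spiro[6-oxabicyclo[3.2.1]octane-2,3'-oxane]-3,6'-dione | C=CC[C@@H]1[C@@H](CO)C(=O)OC[C@]12C(=O)C[C@@H]3OC[C@H]2C3(C)C
F2 | step 9 | (1S,2S,4'S,5S)-8,8-dimethyl-5'-methylidene-4'-(prop-2-en-1-yl)spiro[6-oxabicyclo[3.2.1]octane-2,3'-oxane]-3,6'-dione | C=CC[C@@H]1C(=C)C(=O)OC[C@]12C(=O)C[C@@H]3OC[C@H]2C3(C)C
F3 | step 9 | 2-[(1S,2S,4'S,5S)-8,8-dimethyl-5'-methylidene-3,6'-dioxospiro[6-oxabicyclo[3.2.1]octane-2,3'-oxan]-4'-yl]acetaldehyde | O=CC[C@@H]1C(=C)C(=O)OC[C@]12C(=O)C[C@@H]3OC[C@H]2C3(C)C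
F4 | step 9 | ethyl (1'S,4S,4aR,5'S,8aS)-7-(2-ethoxy-2-oxoacetyl)-6-hydroxy-8',8'-dimethyl-1,3'-dioxooctahydrospiro[isochromene-4,2'-[6]oxabicyclo[3.2.1]octane]-7-carboxylate (C6 and C7 epimers) | CCOC(=O)C(=O)C1(C(=O)OCC)C(O)C[C@@H]2[C@H](C1)C(=O)OC[C@]23C(=O)C[C@@H]4OC[C@H]3C4(C)C
F5 | step 9 | 2-[(1'S,4S,4aR,5'S,8aS)-8',8'-dimethyl-1,3'-dioxo-3,4a,5,8,8a-pentahydrospiro[isochromene-4,2'-[6]oxabicyclo[3.2.1]octan]-7-yl]-2-oxoacetic acid | OC(=O)C(=O)C1=CC[C@@H]2[C@H](C1)C(=O)OC[C@]23C(=O)C[C@@H]4OC[C@H]3C4(C)C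
F6 | step 3 | (5R)-5-{[dimethyl(phenyl)silyl]methyl}-4,4-dimethyl-6-(prop-2-en-1-yl)cyclohex-2-en-1-one (C6 undefined) | C=CCC1C(=O)C=CC(C)(C)[C@@H]1C[Si](C)(C)c1ccccc1
F7 | step 3 | (5S,6S)-5-{[dimethyl(phenyl)silyl]methyl}-6-(hydroxymethyl)-4,4-dimethyl-6-(prop-2-en-1-yl)cyclohex-2-en-1-one | C=CC[C@]1(CO)C(=O)C=CC(C)(C)[C@@H]1C[Si](C)(C)c1ccccc1
F8 | step 3 | (5S,6S)-5-{[dimethyl(phenyl)silyl]methyl}-6-(hydroxymethyl)-6-(3-hydroxypropyl)-4,4-dimethylcyclohex-2-en-1-one | OCCC[C@]1(CO)C(=O)C=CC(C)(C)[C@@H]1C[Si](C)(C)c1ccccc1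
F9 | step 3 | (6S,11S)-11-{[dimethyl(phenyl)silyl]methyl}-10,10-dimethyl-2-oxaspiro[5.5]undec-8-ene-3,7-dione | O=C1CC[C@]2(CO1)C(=O)C=CC(C)(C)[C@@H]2C[Si](C)(C)c1ccccc1
F10 | step 2 | racemic 5-{[dimethyl(phenyl)silyl]methyl}-4,4-dimethylcyclohex-2-en-1-one | O=C1C=CC(C)(C)C(C[Si](C)(C)c2ccccc2)C1
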